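**Retrosynthetic overview**
1. The target comes from its penta-O-benzyl ether by one neutral hydrogenolysis. Every phenol that takes no part in the key step stays benzylated until then.
2. Key disconnection: the pyran ring of the flavan unit is cut at O1–C2, C3–C4 and C4–C4a. This gives an achiral 3-(2,6-dibenzyloxy-4-hydroxyphenyl)flavone, formaldehyde (C4) and 4-vinylphenol (C3, C2 and the 2-aryl ring). The three are rejoined by ortho-quinone methide formation and oxa-[4+2] cycloaddition under a chiral phosphoric acid.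
3. Enabling feature: the benzo ring of the flavan is a phloroglucinol ring in which O1 (on C8a) lies para to the chromone-bearing C6, while O5 and O7 flank that bond. Without the pyran ring the aryl group has a local twofold axis through C6 and C8a, so C4a and C8 are equivalent and O1 is the only oxygen that differs. O1–C8a–C4a–C4 with its bare CH2 is an ortho-quinone methide retron, and the 4-OH of the 2-aryl ring, conjugated with C2, gives the catalyst a handle.
4. The phenol comes from Negishi coupling of a 3-iodoflavone with the arylzinc made from 1,3-bis(benzyloxy)-5-bromo-2-iodobenzene. The para bromine is then exchanged for OH by borylation and oxidation.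
5. Ring order: all benzene rings are bought. The pyrone ring of the flavone is closed first (1,3-diketone, cyclodehydration) and the pyran ring of the flavan is closed last.

Key step: step 8

Assumption: the axis between chromone C3 and flavan C6 is not defined in the target structure, so rotamers or atropisomers about it are treated as one compound and carried on together; the enantiomer of TRIP that gives (2S)-20 is used in step 8, both being equally available.

**Step 1**
Reactants: 1 1-[2,4-bis(benzyloxy)-6-hydroxyphenyl]ethanone; 2 4-(benzyloxy)benzoyl chloride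
Product: 4 1-[2,4-bis(benzyloxy)-6-hydroxyphenyl]-3-[4-(benzyloxy)phenyl]propane-1,3-dione, via dilithium enolate 3 (not isolated)
Conditions: LiN(SiMe3)2 (3.2 equiv), THF, −78 to −10 °C; 2, −78 °C to rt; aq. HCl
Reagents that add atoms: LiN(SiMe3)2, C[Si](C)(C)N([Li])[Si](C)(C)C (lithium of 3 only)
Why: Two equivalents of base turn 1 into the phenolate–enolate dianion 3, whose carbon end is acylated by 2 (crossed Claisen C-acylation, the one-flask form of the Baker–Venkataraman sequence), and the third equivalent stores the acidic 1,3-diketone as its enolate so that it should not react further.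

**Step 2**
Reactants: 4 1-[2,4-bis(benzyloxy)-6-hydroxyphenyl]-3-[4-(benzyloxy)phenyl]propane-1,3-dione
Product: 5 5,7-bis(benzyloxy)-2-[4-(benzyloxy)phenyl]-4H-chromen-4-one
Conditions: p-TsOH·H2O (cat.), PhMe, reflux, Dean–Stark
Reagents that add atoms: none
Why: Acid-catalysed cyclodehydration of an ortho-hydroxyaryl 1,3-diketone is the standard closure of the flavone pyrone ring, and aryl benzyl ethers should tolerate catalytic sulfonic acid in toluene.

**Step 3**
Reactants: 5 5,7-bis(benzyloxy)-2-[4-(benzyloxy)phenyl]-4H-chromen-4-one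
Product: 7 5,7-bis(benzyloxy)-2-[4-(benzyloxy)phenyl]-3-iodo-4H-chromen-4-one, via 3-lithioflavone 6 (not isolated)
Conditions: LiN(iPr)2 (1.3 equiv), THF, −78 °C; I2, −78 to −20 °C
Reagents that add atoms: LiN(iPr)2, CC(C)N([Li])C(C)C (lithium of 6 only); iodine, II
Why: Flavones are deprotonated at C3 by lithium amides at low temperature (vinylic lithiation next to the C4 carbonyl), and an iodine quench should fix the halogen at C3, a position that electrophilic iodination would miss in favour of C6 and C8 of the dialkoxy ring.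

**Step 4**
Reactants: 8 5-bromobenzene-1,3-diol
Product: 9 5-bromo-2-iodobenzene-1,3-diol
Conditions: I2 (1.05 equiv), NaHCO3, H2O/THF, 0 °C to rt
Reagents that add atoms: iodine, II
Why: Electrophilic iodination of free resorcinols with I2 and NaHCO3 in water goes to the carbon between the two hydroxyl groups, as in the preparation of 2-iodoresorcinol, and the bulky bromine next to C4 and C6 should reinforce that preference.

**Step 5**
Reactants: 9 5-bromo-2-iodobenzene-1,3-diol
Product: 10 1,3-bis(benzyloxy)-5-bromo-2-iodobenzene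
Conditions: BnBr (2.3 equiv), K2CO3, DMF, rt to 50 °C
Reagents that add atoms: benzyl bromide, BrCc1ccccc1
Why: Williamson ether synthesis on both phenols should proceed cleanly, and neither aryl halide reacts under these conditions.

**Step 6**
Reactants: 10 1,3-bis(benzyloxy)-5-bromo-2-iodobenzene; 7 5,7-bis(benzyloxy)-2-[4-(benzyloxy)phenyl]-3-iodo-4H-chromen-4-one
Product: 13 5,7-bis(benzyloxy)-3-[2,6-bis(benzyloxy)-4-bromophenyl]-2-[4-(benzyloxy)phenyl]-4H-chromen-4-one, via arylmagnesium chloride 11 (not isolated), via arylzinc chloride 12 (not isolated)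
Conditions: iPrMgCl·LiCl (1.1 equiv), THF, −15 °C; ZnCl2, to rt; then 7, Pd2(dba)3 (2.5 mol %), RuPhos (10 mol %), THF/NMP, 70 °C
Reagents that add atoms: iPrMgCl·LiCl, CC(C)[Mg]Cl.[Li+].[Cl-] (Mg and Cl of 11 only); ZnCl2, Cl[Zn]Cl (Zn and Cl of 12 only)
Why: Iodine–magnesium exchange is much faster at C–I than at C–Br, the arylzinc tolerates the chromone carbonyl, and Negishi coupling with a bulky dialkylbiarylphosphine is the reaction type of choice for bonds flanked by four ortho substituents, the activated C3–I bond of 7 adding to palladium far faster than the electron-rich aryl bromide.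

**Step 7**
Reactants: 13 5,7-bis(benzyloxy)-3-[2,6-bis(benzyloxy)-4-bromophenyl]-2-[4-(benzyloxy)phenyl]-4H-chromen-4-one
Product: 15 5,7-bis(benzyloxy)-3-[2,6-bis(benzyloxy)-4-hydroxyphenyl]-2-[4-(benzyloxy)phenyl]-4H-chromen-4-one, via pinacol boronate 14 (not isolated)
Conditions: B2pin2, PdCl2(dppf) (5 mol %), KOAc, 1,4-dioxane, 90 °C; then 30 % H2O2, aq. NaOH, THF, 0 °C
Reagents that add atoms: bis(pinacolato)diboron, CC1(C)OB(OC1(C)C)B1OC(C)(C)C(C)(C)O1 (boronate of 14 only); hydrogen peroxide, OO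
Why: Miyaura borylation of the unhindered aryl bromide followed by peroxide oxidation of the C–B bond (1,2-aryl shift from boron to oxygen) should place the free hydroxyl exactly para to the biaryl bond while every other oxygen stays benzylated.

**Step 8**
Reactants: 15 5,7-bis(benzyloxy)-3-[2,6-bis(benzyloxy)-4-hydroxyphenyl]-2-[4-(benzyloxy)phenyl]-4H-chromen-4-one; 16 formaldehyde (used as paraformaldehyde); 17 4-vinylphenol
Product: 20 5,7-bis(benzyloxy)-3-[(2S)-5,7-bis(benzyloxy)-2-(4-hydroxyphenyl)-3,4-dihydro-2H-chromen-6-yl]-2-[4-(benzyloxy)phenyl]-4H-chromen-4-one, via salicyl alcohol 18 (not isolated), via ortho-quinone methide 19 (not isolated)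
Conditions: (CH2O)n (2 equiv), 17 (5 equiv), TRIP [3,3'-bis(2,4,6-triisopropylphenyl)-1,1'-binaphthyl-2,2'-diyl hydrogen phosphate] (10 mol %) of the enantiomeric series that gives the (2S)-flavan, 4 Å MS, BHT (trace), PhMe, 40 °C; 15 added over 10 h
Reagents that add atoms: none
Why: Proposed new method: the phosphoric acid should first catalyse Friedel–Crafts hydroxymethylation of 15 by formaldehyde at one of the two equivalent carbons ortho to its only free OH (C4a–C4 bond, 18), then dehydrate this trioxygenated benzylic alcohol to the ortho-quinone methide 19, whose O=C–C=CH2 unit adds across the vinyl group of 17 in an inverse-electron-demand oxa-[4+2] cycloaddition that forms C4–C3 and O1–C2 and restores the aromatic ring (flavan numbering). The closest known reaction types are the racemic three-component ortho-quinone methide hetero-Diels–Alder reaction of phloroglucinols, paraformaldehyde and alkenes and the chiral-phosphoric-acid-catalysed [4+2] cycloaddition of in situ ortho-quinone methides with hydroxystyrenes; new are the unsubstituted formaldehyde-derived methide, the para-hydroxystyrene partner and the merger into one asymmetric operation. The pyran ring closes by [4+2] cycloaddition, or, in the asynchronous limit where C4–C3 forms first and leaves a para-quinone methide of the former vinylphenol, by 6-exo-trig oxa-1,6-addition of O1 to C2. C2 is the only new stereocentre and is controlled by the catalyst, which should bridge the methide oxygen (through P–OH) and the 4-OH of 17 (through P=O) so that one enantiotopic face of C2 meets O1 inside the pocket of the 3,3'-aryl groups. The step needs site selectivity (secured by the local twofold symmetry of the aryl ring and by benzylation of the two oxygens flanking the biaryl bond, so that only O1 can become the methide oxygen and only the 6-linked flavan can form), orientation (the nucleophilic CH2 terminus of 17 bonds to the electrophilic methide CH2, which puts the aryl group on C2) and chemoselectivity over diarylmethane formation (excess 17, slow addition of 15, reversibility of any O-alkylation, and no free ortho-hydroxyl left in 20 for a second methide).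

**Step 9**
Reactants: 20 5,7-bis(benzyloxy)-3-[(2S)-5,7-bis(benzyloxy)-2-(4-hydroxyphenyl)-3,4-dihydro-2H-chromen-6-yl]-2-[4-(benzyloxy)phenyl]-4H-chromen-4-one
Product: 21 5,7-dihydroxy-3-[(2S)-5,7-dihydroxy-2-(4-hydroxyphenyl)-3,4-dihydro-2H-chromen-6-yl]-2-(4-hydroxyphenyl)-4H-chromen-4-one (CNP0304187.1)
Conditions: H2 (1 atm), Pd(OH)2/C, THF/MeOH, rt
Reagents that add atoms: none
Why: Hydrogenolysis of aryl benzyl ethers under neutral conditions, the usual last step in the catechin and flavan series, should spare the cyclic C2–O1 bond and the tetrasubstituted C2=C3 bond of the chromone, and without acid or base the C2 stereocentre cannot open to a quinone methide and is not scrambled.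

**Compound list**
1 | 1-[2,4-bis(benzyloxy)-6-hydroxyphenyl]ethanone | CC(=O)c1c(O)cc(OCc2ccccc2)cc1OCc1ccccc1 | starting material
2 | 4-(benzyloxy)benzoyl chloride | O=C(Cl)c1ccc(OCc2ccccc2)cc1 | starting material
3 | dilithium phenolate–enolate of 1 | C=C(O[Li])c1c(O[Li])cc(OCc2ccccc2)cc1OCc1ccccc1 | intermediate
4 | 1-[2,4-bis(benzyloxy)-6-hydroxyphenyl]-3-[4-(benzyloxy)phenyl]propane-1,3-dione | O=C(CC(=O)c1ccc(OCc2ccccc2)cc1)c1c(O)cc(OCc2ccccc2)cc1OCc1ccccc1 | intermediate
5 | 5,7-bis(benzyloxy)-2-[4-(benzyloxy)phenyl]-4H-chromen-4-one | O=c1cc(-c2ccc(OCc3ccccc3)cc2)oc2cc(OCc3ccccc3)cc(OCc3ccccc3)c12 | intermediate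
6 | 3-lithio derivative of 5 | [Li]c1c(-c2ccc(OCc3ccccc3)cc2)oc2cc(OCc3ccccc3)cc(OCc3ccccc3)c2c1=O | intermediate
7 | 5,7-bis(benzyloxy)-2-[4-(benzyloxy)phenyl]-3-iodo-4H-chromen-4-one | O=c1c(I)c(-c2ccc(OCc3ccccc3)cc2)oc2cc(OCc3ccccc3)cc(OCc3ccccc3)c12 | intermediate
8 | 5-bromobenzene-1,3-diol | Oc1cc(O)cc(Br)c1 | starting material
9 | 5-bromo-2-iodobenzene-1,3-diol | Oc1cc(Br)cc(O)c1I | intermediate
10 | 1,3-bis(benzyloxy)-5-bromo-2-iodobenzene | Brc1cc(OCc2ccccc2)c(I)c(OCc2ccccc2)c1 | intermediate
11 | [2,6-bis(benzyloxy)-4-bromophenyl]magnesium chloride | Cl[Mg]c1c(OCc2ccccc2)cc(Br)cc1OCc1ccccc1 | intermediate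
12 | [2,6-bis(benzyloxy)-4-bromophenyl]zinc chloride | Cl[Zn]c1c(OCc2ccccc2)cc(Br)cc1OCc1ccccc1 | intermediate
13 | 5,7-bis(benzyloxy)-3-[2,6-bis(benzyloxy)-4-bromophenyl]-2-[4-(benzyloxy)phenyl]-4H-chromen-4-one | O=c1c(-c2c(OCc3ccccc3)cc(Br)cc2OCc2ccccc2)c(-c2ccc(OCc3ccccc3)cc2)oc2cc(OCc3ccccc3)cc(OCc3ccccc3)c12 | intermediate
14 | pinacol boronate of 13 (Bpin in place of Br) | O=c1c(-c2c(OCc3ccccc3)cc(B3OC(C)(C)C(C)(C)O3)cc2OCc2ccccc2)c(-c2ccc(OCc3ccccc3)cc2)oc2cc(OCc3ccccc3)cc(OCc3ccccc3)c12 | intermediate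
15 | 5,7-bis(benzyloxy)-3-[2,6-bis(benzyloxy)-4-hydroxyphenyl]-2-[4-(benzyloxy)phenyl]-4H-chromen-4-one | O=c1c(-c2c(OCc3ccccc3)cc(O)cc2OCc2ccccc2)c(-c2ccc(OCc3ccccc3)cc2)oc2cc(OCc3ccccc3)cc(OCc3ccccc3)c12 | intermediate
16 | formaldehyde (used as paraformaldehyde) | C=O | starting material
17 | 4-vinylphenol | C=Cc1ccc(O)cc1 | starting material
18 | 5,7-bis(benzyloxy)-3-[2,6-bis(benzyloxy)-4-hydroxy-3-(hydroxymethyl)phenyl]-2-[4-(benzyloxy)phenyl]-4H-chromen-4-one | OCc1c(O)cc(OCc2ccccc2)c(-c2c(-c3ccc(OCc4ccccc4)cc3)oc3cc(OCc4ccccc4)cc(OCc4ccccc4)c3c2=O)c1OCc1ccccc1 | intermediate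
19 | ortho-quinone methide: 3-[2,6-bis(benzyloxy)-3-methylidene-4-oxocyclohexa-1,5-dien-1-yl]-5,7-bis(benzyloxy)-2-[4-(benzyloxy)phenyl]-4H-chromen-4-one | C=C1C(=O)C=C(OCc2ccccc2)C(c2c(-c3ccc(OCc4ccccc4)cc3)oc3cc(OCc4ccccc4)cc(OCc4ccccc4)c3c2=O)=C1OCc1ccccc1 | intermediate
20 | 5,7-bis(benzyloxy)-3-[(2S)-5,7-bis(benzyloxy)-2-(4-hydroxyphenyl)-3,4-dihydro-2H-chromen-6-yl]-2-[4-(benzyloxy)phenyl]-4H-chromen-4-one | O=c1c(-c2c(OCc4ccccc4)cc3c(c2OCc2ccccc2)CC[C@@H](c2ccc(O)cc2)O3)c(-c2ccc(OCc3ccccc3)cc2)oc2cc(OCc3ccccc3)cc(OCc3ccccc3)c12 | intermediate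
21 | 5,7-dihydroxy-3-[(2S)-5,7-dihydroxy-2-(4-hydroxyphenyl)-3,4-dihydro-2H-chromen-6-yl]-2-(4-hydroxyphenyl)-4H-chromen-4-one | O=c1c(-c2c(O)cc3c(c2O)CC[C@@H](c2ccc(O)cc2)O3)c(-c2ccc(O)cc2)oc2cc(O)cc(O)c12 | target

**Total step count:** 9. **Longest linear sequence:** 7 (steps 1, 2, 3, 6, 7, 8, 9).

**Steps most likely to fail**

1. Step 8.
 - What may go wrong: the quinone methide may be intercepted by a second molecule of 15 or by the product, giving methylene bridging. The vinylphenol may oligomerise under acid, and paraformaldehyde may depolymerise too slowly. Facial selectivity at C2 may be poor because the catalyst contacts lie far from the forming C–O bond.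
 - Fallback (known chemistry): it sets out from 15 and comes back at 21. Ortho-formylation of 15 (MgCl2, Et3N, (CH2O)n, MeCN, reflux; Casnati–Skattebøl) gives the salicylaldehyde F1. Wittig olefination with the stabilised ylide Ph3P=CHC(O)C6H4-4-OBn (PhMe, 80 °C) gives the (E)-enone F2. Noyori-type asymmetric transfer hydrogenation with RuCl[(R,R)-TsDPEN](p-cymene) and HCO2Na in H2O/iPrOH reduces first C=C and then C=O to the (R)-benzylic alcohol F3. Mitsunobu etherification (PPh3, DIAD, THF, 0 °C) closes the pyran ring with inversion to the (2S)-hexabenzyl ether F4, which is hydrogenolysed under the conditions of step 9 to 21.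

2. Step 6.
 - What may go wrong: transmetalation and reductive elimination at a bond flanked by four ortho substituents may be slower than protodemetalation of 12 and hydrodeiodination of 7.
 - Fallback: it sets out from 1, 10 and 2 and comes back at 13. It makes the aryl–carbon bond before the pyrone ring exists. Compound 1 is benzylated (BnBr, K2CO3, DMF) to the tribenzyl ketone F5. Palladium-catalysed ketone α-arylation with 10 at its C–I bond (Pd2(dba)3, XPhos, NaOtBu, PhMe, 80 °C) gives the deoxybenzoin F6. Chelation-controlled cleavage of one benzyl ether ortho to the carbonyl (BCl3, CH2Cl2, −78 °C) gives the hydroxy-deoxybenzoin F7. O-aroylation with 2 and Baker–Venkataraman acyl shift (K2CO3, acetone, reflux) give the 2-aryl-1,3-diketone F8, and cyclodehydration (p-TsOH, PhMe, reflux) closes the pyrone ring to 13.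

3. Step 3.
 - What may go wrong: the 3-lithio species may open by β-elimination of the ring oxygen to an alkynone phenolate, or the lithiation may stay incomplete.
 - Fallback: it sets out from 5 and 10 and comes back at 13. It reverses the polarity of the coupling, so no iodoflavone is needed. Compound 5 is zincated at C3 with (2,2,6,6-tetramethylpiperidin-1-yl)zinc chloride·LiCl (TMPZnCl·LiCl, THF, rt) to the configurationally and thermally robust chromon-3-ylzinc chloride F9. This is coupled directly with the C–I bond of 10 (Pd2(dba)3, RuPhos, THF, 60 °C) to give 13, replacing steps 3 and 6.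

**Further compounds**
F1 | step 8 | 2,4-bis(benzyloxy)-3-{5,7-bis(benzyloxy)-2-[4-(benzyloxy)phenyl]-4-oxo-4H-chromen-3-yl}-6-hydroxybenzaldehyde | O=Cc1c(O)cc(OCc2ccccc2)c(-c2c(-c3ccc(OCc4ccccc4)cc3)oc3cc(OCc4ccccc4)cc(OCc4ccccc4)c3c2=O)c1OCc1ccccc1
F2 | step 8 | 5,7-bis(benzyloxy)-3-{2,6-bis(benzyloxy)-3-[(E)-3-[4-(benzyloxy)phenyl]-3-oxoprop-1-enyl]-4-hydroxyphenyl}-2-[4-(benzyloxy)phenyl]-4H-chromen-4-one | O=C(/C=C/c1c(O)cc(OCc2ccccc2)c(-c2c(-c3ccc(OCc4ccccc4)cc3)oc3cc(OCc4ccccc4)cc(OCc4ccccc4)c3c2=O)c1OCc1ccccc1)c1ccc(OCc2ccccc2)cc1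
F3 | step 8 | 5,7-bis(benzyloxy)-3-{2,6-bis(benzyloxy)-3-[(3R)-3-[4-(benzyloxy)phenyl]-3-hydroxypropyl]-4-hydroxyphenyl}-2-[4-(benzyloxy)phenyl]-4H-chromen-4-one | O[C@H](CCc1c(O)cc(OCc2ccccc2)c(-c2c(-c3ccc(OCc4ccccc4)cc3)oc3cc(OCc4ccccc4)cc(OCc4ccccc4)c3c2=O)c1OCc1ccccc1)c1ccc(OCc2ccccc2)cc1
F4 | step 8 | 5,7-bis(benzyloxy)-3-{(2S)-5,7-bis(benzyloxy)-2-[4-(benzyloxy)phenyl]-3,4-dihydro-2H-chromen-6-yl}-2-[4-(benzyloxy)phenyl]-4H-chromen-4-one | O=c1c(-c2c(OCc4ccccc4)cc3c(c2OCc2ccccc2)CC[C@@H](c2ccc(OCc4ccccc4)cc2)O3)c(-c2ccc(OCc3ccccc3)cc2)oc2cc(OCc3ccccc3)cc(OCc3ccccc3)c12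
F5 | step 6 | 1-[2,4,6-tris(benzyloxy)phenyl]ethanone | CC(=O)c1c(OCc2ccccc2)cc(OCc2ccccc2)cc1OCc1ccccc1
F6 | step 6 | 2-[2,6-bis(benzyloxy)-4-bromophenyl]-1-[2,4,6-tris(benzyloxy)phenyl]ethanone | O=C(Cc1c(OCc2ccccc2)cc(Br)cc1OCc1ccccc1)c1c(OCc2ccccc2)cc(OCc2ccccc2)cc1OCc1ccccc1
F7 | step 6 | 2-[2,6-bis(benzyloxy)-4-bromophenyl]-1-[2,4-bis(benzyloxy)-6-hydroxyphenyl]ethanone | O=C(Cc1c(OCc2ccccc2)cc(Br)cc1OCc1ccccc1)c1c(O)cc(OCc2ccccc2)cc1OCc1ccccc1
F8 | step 6 | 2-[2,6-bis(benzyloxy)-4-bromophenyl]-1-[2,4-bis(benzyloxy)-6-hydroxyphenyl]-3-[4-(benzyloxy)phenyl]propane-1,3-dione | O=C(c1ccc(OCc2ccccc2)cc1)C(c1c(OCc2ccccc2)cc(Br)cc1OCc1ccccc1)C(=O)c1c(O)cc(OCc2ccccc2)cc1OCc1ccccc1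
F9 | step 3 | {5,7-bis(benzyloxy)-2-[4-(benzyloxy)phenyl]-4-oxo-4H-chromen-3-yl}zinc chloride | Cl[Zn]c1c(-c2ccc(OCc3ccccc3)cc2)oc2cc(OCc3ccccc3)cc(OCc3ccccc3)c2c1=O
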